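**Retrosynthetic overview**
1. Bisoflavolin H (19) comes from fourfold O-demethylation of tetramethyl ether 18, and 18 from loss of water at the C3″ carbinol of 3-hydroxychromanone 17.
2. Feature used: in the pyranone ring of the genistein half (O1″, C2″, C3″, C4″, C4a″, C8a″), C4″ (ring carbonyl on C4a″ of the phloroglucinol ring) and C3″ (bearing the 4-oxyphenyl ring) are both carbonyl-level carbons once O1″–C2″ is drawn as an aryl phenacyl ether. The C3″–C4″ bond is therefore made by a carbene-catalysed crossed benzoin closure of keto-aldehyde 16.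
3. 16 comes from phenacylation of salicylaldehyde 14, and 14 from phenol-directed ortho-formylation of 12. The directing hydroxyl sits next to the aryloxy carbon and becomes O1″, so the diaryl ether oxygen can only end at C8″. A Lewis-acid demethylation of a 3-aryloxy-2,4,6-trimethoxybenzaldehyde is avoided because it could not reliably tell the two ortho methoxy groups apart.
4. 12 comes from Ullmann C–O coupling of iodoisoflavone 6 (deoxybenzoin route from 2-chlororesorcinol and 4-iodophenylacetic acid) with MOM-protected phenol 10 (Baeyer–Villiger/Dakin degradation of 2-hydroxy-4,6-dimethoxybenzaldehyde).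
5. Ring order: the chlorinated pyranone first (step 2), the genistein pyranone last (closed in step 10, made aromatic in step 11).

Key step: step 10

Remark: the target has no stereocentre, so no enantiomer has to be chosen. The only stereocentre formed on the way (C3″ of 17) is racemic and is erased in step 11.

**Route**

Step 1
Reactants: 1 2-chlororesorcinol; 2 4-iodophenylacetic acid
Product: 3 1-(3-chloro-2,4-dihydroxyphenyl)-2-(4-iodophenyl)ethan-1-one
Conditions: BF3·OEt2 (as solvent), 85 °C; then aq. NaOAc
Reagents that add atoms: none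
Why: Friedel–Crafts (Nencki-type) acylation at C4 of the resorcinol, ortho and para to the two hydroxyls (C4 and C6 are equivalent, C2 carries Cl), with the product held as a BF2 chelate that prevents a second acylation.

Step 2
Reactants: 3 1-(3-chloro-2,4-dihydroxyphenyl)-2-(4-iodophenyl)ethan-1-one
Product: 5 8-chloro-7-hydroxy-3-(4-iodophenyl)-4H-chromen-4-one, via enaminone 4 (not isolated)
Conditions: DMF-DMA, THF, reflux; then dilute HCl
Reagents that add atoms: N,N-dimethylformamide dimethyl acetal, COC(OC)N(C)C
Why: Condensation of the benzylic methylene with the amide acetal gives the enaminone, and addition–elimination by the ortho hydroxyl (loss of dimethylamine) closes the pyranone (deoxybenzoin isoflavone synthesis); any 7-O-methylated material formed by the reagent converges on 6 in step 3.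

Step 3
Reactants: 5 8-chloro-7-hydroxy-3-(4-iodophenyl)-4H-chromen-4-one
Product: 6 8-chloro-3-(4-iodophenyl)-7-methoxy-4H-chromen-4-one
Conditions: MeI, K2CO3, acetone, reflux
Reagents that add atoms: iodomethane, CI
Why: Williamson O-methylation of the only hydroxyl, an acidic vinylogous carboxylic acid OH.

Step 4
Reactants: 7 2-hydroxy-4,6-dimethoxybenzaldehyde
Product: 8 2,4-dimethoxy-6-(methoxymethoxy)benzaldehyde
Conditions: MOMCl, K2CO3, DMF, 0 °C → rt
Reagents that add atoms: chloromethyl methyl ether, COCCl
Why: O-alkylation of the phenoxide marks the oxygen that will become O1″ with an acetal that survives peracid, base and copper and is later removed by acid without touching the methyl ethers.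

Step 5
Reactants: 8 2,4-dimethoxy-6-(methoxymethoxy)benzaldehyde
Product: 10 2,4-dimethoxy-6-(methoxymethoxy)phenol, via aryl formate 9 (not isolated)
Conditions: mCPBA, CH2Cl2, 0 °C → rt; aq. NaHCO3 wash; then K2CO3 (cat.), MeOH, rt, argon
Reagents that add atoms: mCPBA, O=C(OO)c1cccc(Cl)c1
Why: Baeyer–Villiger (Dakin-type) oxidation, in which the electron-rich aryl group migrates in preference to hydrogen in the Criegee adduct, followed by methanolysis of the formate to the phenol.

Step 6
Reactants: 6 8-chloro-3-(4-iodophenyl)-7-methoxy-4H-chromen-4-one; 10 2,4-dimethoxy-6-(methoxymethoxy)phenol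
Product: 11 8-chloro-3-{4-[2,4-dimethoxy-6-(methoxymethoxy)phenoxy]phenyl}-7-methoxy-4H-chromen-4-one
Conditions: CuI (10 mol %), picolinic acid (20 mol %), K3PO4, DMSO (dry), 90 °C, argon
Reagents that add atoms: none
Why: Ullmann-type C–O coupling with a ligand suited to di-ortho-substituted phenols; copper inserts into the C–I bond far faster than into the hindered, electron-rich C8–Cl bond, and dry phosphate avoids hydroxide attack on the pyranone.

Step 7
Reactants: 11 8-chloro-3-{4-[2,4-dimethoxy-6-(methoxymethoxy)phenoxy]phenyl}-7-methoxy-4H-chromen-4-one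
Product: 12 8-chloro-3-[4-(2-hydroxy-4,6-dimethoxyphenoxy)phenyl]-7-methoxy-4H-chromen-4-one
Conditions: conc. HCl (cat.), MeOH/THF, 50 °C
Reagents that add atoms: none
Why: Acid-catalysed acetal exchange removes the MOM group through its oxocarbenium ion (trapped by methanol), while aryl methyl ethers, the diaryl ether and the chromone are stable to dilute acid.

Step 8
Reactants: 12 8-chloro-3-[4-(2-hydroxy-4,6-dimethoxyphenoxy)phenyl]-7-methoxy-4H-chromen-4-one
Product: 14 3-[4-(8-chloro-7-methoxy-4-oxo-4H-chromen-3-yl)phenoxy]-2-hydroxy-4,6-dimethoxybenzaldehyde, via hydroxymethyl phenol 13 (not isolated)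
Conditions: MgCl2, Et3N, (CH2O)n, MeCN, reflux; then 1 M HCl
Reagents that add atoms: paraformaldehyde (reacts as formaldehyde), C=O
Why: Casnati–Skattebøl ortho-formylation, in which the magnesium phenoxide delivers formaldehyde through a six-membered chelate to the only free ortho carbon (the other carries the aryloxy group) and the salicyl alkoxide is oxidised in place by a second formaldehyde (Oppenauer-type hydride transfer), so the reactive CH between the two methoxy groups is left alone.

Step 9
Reactants: 14 3-[4-(8-chloro-7-methoxy-4-oxo-4H-chromen-3-yl)phenoxy]-2-hydroxy-4,6-dimethoxybenzaldehyde; 15 2-bromo-4′-methoxyacetophenone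
Product: 16 3-[4-(8-chloro-7-methoxy-4-oxo-4H-chromen-3-yl)phenoxy]-4,6-dimethoxy-2-[2-(4-methoxyphenyl)-2-oxoethoxy]benzaldehyde
Conditions: K2CO3, DMF, 0 °C → rt (no heating)
Reagents that add atoms: none
Why: Williamson SN2 alkylation of the phenoxide by the very reactive α-bromoketone fixes O1″–C2″, and mild carbonate at low temperature should stop at the ether before the OCH2 group can condense onto the aldehyde (Rap–Stoermer benzofuran formation).

Step 10
Reactants: 16 3-[4-(8-chloro-7-methoxy-4-oxo-4H-chromen-3-yl)phenoxy]-4,6-dimethoxy-2-[2-(4-methoxyphenyl)-2-oxoethoxy]benzaldehyde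
Product: 17 rac-8-[4-(8-chloro-7-methoxy-4-oxo-4H-chromen-3-yl)phenoxy]-3-hydroxy-5,7-dimethoxy-3-(4-methoxyphenyl)chroman-4-one
Conditions: 2-mesityl-6,7-dihydro-5H-pyrrolo[2,1-c][1,2,4]triazol-2-ium chloride (20 mol %), DBU (18 mol %), toluene (degassed), rt → 40 °C, argon
Reagents that add atoms: none
Why: The carbene released from the triazolium salt adds to the formyl carbon (future C4″), a proton shift gives the Breslow enaminol, its nucleophilic carbon attacks the tethered 4-methoxyphenyl ketone (future C3″), and collapse of the adduct expels the carbene to leave the α-ketol. The closest known reaction type is the carbene-catalysed intramolecular crossed aldehyde–ketone benzoin reaction of 2-(2-oxoalkoxy)benzaldehydes to 3-hydroxychroman-4-ones. The pyranone ring closes in the 6-exo-trig mode, the ketone oxygen lying outside the ring being formed. The new stereocentre C3″ is formed without control by the achiral catalyst, so 17 is racemic, which is harmless because this carbon becomes sp2 in step 11. The step needs acyl-anion addition to the ketone to win over aldehyde self-condensation and over base-mediated aldol closure of the OCH2 group onto the aldehyde: only the aldehyde can form a Breslow intermediate, the six-atom tether makes the crossed path intramolecular, the formyl group flanked by two oxygen substituents resists dimerisation, and the amidine is kept below the azolium loading so that little free base remains. The place of the aryloxy group (C8″, not C6″) is not decided here, since it was fixed when the directing hydroxyl of 12 became O1″.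

Step 11
Reactants: 17 rac-8-[4-(8-chloro-7-methoxy-4-oxo-4H-chromen-3-yl)phenoxy]-3-hydroxy-5,7-dimethoxy-3-(4-methoxyphenyl)chroman-4-one
Product: 18 8-[4-(8-chloro-7-methoxy-4-oxo-4H-chromen-3-yl)phenoxy]-5,7-dimethoxy-3-(4-methoxyphenyl)-4H-chromen-4-one
Conditions: TsOH·H2O (20 mol %), toluene, reflux, Dean–Stark
Reagents that add atoms: none
Why: Acid-catalysed E1 dehydration of the tertiary benzylic carbinol, in which the C3″ cation is stabilised by the 4-methoxyphenyl ring (the neighbouring carbonyl is a vinylogous ester of three ring oxygens and destabilises it little) and loss of a C2″ proton next to O1″ gives the conjugated pyranone, with water removed azeotropically.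

Step 12
Reactants: 18 8-[4-(8-chloro-7-methoxy-4-oxo-4H-chromen-3-yl)phenoxy]-5,7-dimethoxy-3-(4-methoxyphenyl)-4H-chromen-4-one
Product: 19 Bisoflavolin H, 8-[4-(8-chloro-7-hydroxy-4-oxo-4H-chromen-3-yl)phenoxy]-5,7-dihydroxy-3-(4-hydroxyphenyl)-4H-chromen-4-one
Conditions: BBr3 (12 equiv), CH2Cl2, −78 °C → rt; then ice-water
Reagents that add atoms: none
Why: Lewis-acid ether cleavage, in which boron binds each methoxy oxygen and bromide attacks the methyl carbon (SN2), so the four aryl methyl ethers fall (the chelated 5″-OMe first) while the diaryl ether, which offers no sp3 carbon, the aryl chloride and both pyranones should survive.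

**Compound list**
1 | 2-chlororesorcinol (2-chlorobenzene-1,3-diol) | Oc1cccc(O)c1Cl | starting material
2 | 4-iodophenylacetic acid | O=C(O)Cc1ccc(I)cc1 | starting material
3 | 1-(3-chloro-2,4-dihydroxyphenyl)-2-(4-iodophenyl)ethan-1-one | O=C(Cc1ccc(I)cc1)c1ccc(O)c(Cl)c1O | intermediate
4 | 1-(3-chloro-2,4-dihydroxyphenyl)-3-(dimethylamino)-2-(4-iodophenyl)prop-2-en-1-one (enaminone; double-bond geometry not defined; not isolated) | CN(C)C=C(C(=O)c1ccc(O)c(Cl)c1O)c1ccc(I)cc1 | intermediate
5 | 8-chloro-7-hydroxy-3-(4-iodophenyl)-4H-chromen-4-one | O=c1c(-c2ccc(I)cc2)coc2c(Cl)c(O)ccc12 | intermediate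
6 | 8-chloro-3-(4-iodophenyl)-7-methoxy-4H-chromen-4-one | O=c1c(-c2ccc(I)cc2)coc2c(Cl)c(OC)ccc12 | intermediate
7 | 2-hydroxy-4,6-dimethoxybenzaldehyde | O=Cc1c(O)cc(OC)cc1OC | starting material
8 | 2,4-dimethoxy-6-(methoxymethoxy)benzaldehyde | O=Cc1c(OCOC)cc(OC)cc1OC | intermediate
9 | 2,4-dimethoxy-6-(methoxymethoxy)phenyl formate (not isolated) | O=COc1c(OCOC)cc(OC)cc1OC | intermediate
10 | 2,4-dimethoxy-6-(methoxymethoxy)phenol | Oc1c(OCOC)cc(OC)cc1OC | intermediate
11 | 8-chloro-3-{4-[2,4-dimethoxy-6-(methoxymethoxy)phenoxy]phenyl}-7-methoxy-4H-chromen-4-one | O=c1c(-c2ccc(Oc3c(OCOC)cc(OC)cc3OC)cc2)coc2c(Cl)c(OC)ccc12 | intermediate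
12 | 8-chloro-3-[4-(2-hydroxy-4,6-dimethoxyphenoxy)phenyl]-7-methoxy-4H-chromen-4-one | O=c1c(-c2ccc(Oc3c(O)cc(OC)cc3OC)cc2)coc2c(Cl)c(OC)ccc12 | intermediate
13 | 8-chloro-3-{4-[2-hydroxy-3-(hydroxymethyl)-4,6-dimethoxyphenoxy]phenyl}-7-methoxy-4H-chromen-4-one (formed as its magnesium alkoxide; not isolated) | O=c1c(-c2ccc(Oc3c(O)c(CO)c(OC)cc3OC)cc2)coc2c(Cl)c(OC)ccc12 | intermediate
14 | 3-[4-(8-chloro-7-methoxy-4-oxo-4H-chromen-3-yl)phenoxy]-2-hydroxy-4,6-dimethoxybenzaldehyde | O=Cc1c(O)c(Oc2ccc(-c3coc4c(Cl)c(OC)ccc4c3=O)cc2)c(OC)cc1OC | intermediate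
15 | 2-bromo-4′-methoxyacetophenone | COc1ccc(C(=O)CBr)cc1 | starting material
16 | 3-[4-(8-chloro-7-methoxy-4-oxo-4H-chromen-3-yl)phenoxy]-4,6-dimethoxy-2-[2-(4-methoxyphenyl)-2-oxoethoxy]benzaldehyde | O=Cc1c(OC)cc(OC)c(Oc2ccc(-c3coc4c(Cl)c(OC)ccc4c3=O)cc2)c1OCC(=O)c1ccc(OC)cc1 | intermediate
17 | rac-8-[4-(8-chloro-7-methoxy-4-oxo-4H-chromen-3-yl)phenoxy]-3-hydroxy-5,7-dimethoxy-3-(4-methoxyphenyl)chroman-4-one (racemic at C3) | O=C1c2c(OC)cc(OC)c(Oc3ccc(-c4coc5c(Cl)c(OC)ccc5c4=O)cc3)c2OCC1(O)c1ccc(OC)cc1 | intermediate
18 | 8-[4-(8-chloro-7-methoxy-4-oxo-4H-chromen-3-yl)phenoxy]-5,7-dimethoxy-3-(4-methoxyphenyl)-4H-chromen-4-one | O=c1c(-c2ccc(Oc3c(OC)cc(OC)c4c(=O)c(-c5ccc(OC)cc5)coc34)cc2)coc2c(Cl)c(OC)ccc12 | intermediate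
19 | Bisoflavolin H (achiral) | O=c1c(-c2ccc(Oc3c(O)cc(O)c4c(=O)c(-c5ccc(O)cc5)coc34)cc2)coc2c(Cl)c(O)ccc12 | target

**Step count**
Total steps: 12. Longest linear sequence: 10 (steps 1–3, then 6–12); steps 4–5 form the two-step branch to phenol 10.

**Steps most likely to fail**

Step 10. Carbene addition to the doubly ortho-substituted, electron-rich aldehyde may be too slow, so that base-mediated aldol closure of the OCH2 group onto the aldehyde, with loss of water to a benzofuran, takes over. The fallback gives up the C3″–C4″ closure and builds the genistein pyranone by the deoxybenzoin route. It sets out from phenol 12, which should be acylated with 4-methoxyphenylacetic acid in BF3·OEt2 at 80 °C. Boron chelation should direct the acyl group to the carbon ortho to the free hydroxyl, as in the acylation of 3,5-dimethoxyphenol, to give 1-{3-[4-(8-chloro-7-methoxy-4-oxo-4H-chromen-3-yl)phenoxy]-2-hydroxy-4,6-dimethoxyphenyl}-2-(4-methoxyphenyl)ethan-1-one F1. Heating F1 with DMF-DMA in THF should give the enaminone F2, which should close with loss of dimethylamine. The fallback comes back to the route at 18.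

Step 11. Ionisation at a carbon next to a carbonyl may be sluggish, and acid-induced acyloin (α-ketol) rearrangement by 1,2-shift of the aryl group or of C2″ may compete with proton loss. The fallback removes the hydroxyl reductively and then introduces the double bond by oxidation. It sets out from 17. SmI2 in THF/MeOH at −78 °C should cleave the C3″–O bond next to the ketone (electron transfer, loss of hydroxide, protonation of the samarium enolate) to give the isoflavanone rac-8-[4-(8-chloro-7-methoxy-4-oxo-4H-chromen-3-yl)phenoxy]-5,7-dimethoxy-3-(4-methoxyphenyl)chroman-4-one F3. DDQ in dioxane at reflux should then dehydrogenate C2″–C3″. The fallback comes back at 18.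

Step 6. The electron-rich phenoxide may be oxidised, C–O bond formation at the di-ortho-substituted oxygen may be slow, and the pyranone may be opened by base at 90 °C. The fallback reverses the roles to an oxidative copper(II) coupling at room temperature. It sets out from 6. Miyaura borylation (B2pin2, PdCl2(dppf), KOAc, dioxane, 80 °C, selective for C–I over C–Cl) should give 8-chloro-7-methoxy-3-[4-(4,4,5,5-tetramethyl-1,3,2-dioxaborolan-2-yl)phenyl]-4H-chromen-4-one F4. NaIO4/NH4OAc in acetone–water should free [4-(8-chloro-7-methoxy-4-oxo-4H-chromen-3-yl)phenyl]boronic acid F5. Chan–Evans–Lam coupling of F5 with phenol 10 (Cu(OAc)2, pyridine, 4 Å sieves, CH2Cl2, air, rt) comes back to the route at 11.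

**Further compounds**
F1 | step 10 | 1-{3-[4-(8-chloro-7-methoxy-4-oxo-4H-chromen-3-yl)phenoxy]-2-hydroxy-4,6-dimethoxyphenyl}-2-(4-methoxyphenyl)ethan-1-one | O=C(Cc1ccc(OC)cc1)c1c(O)c(Oc2ccc(-c3coc4c(Cl)c(OC)ccc4c3=O)cc2)c(OC)cc1OC
F2 | step 10 | 1-{3-[4-(8-chloro-7-methoxy-4-oxo-4H-chromen-3-yl)phenoxy]-2-hydroxy-4,6-dimethoxyphenyl}-3-(dimethylamino)-2-(4-methoxyphenyl)prop-2-en-1-one (double-bond geometry not defined) | CN(C)C=C(C(=O)c1c(O)c(Oc2ccc(-c3coc4c(Cl)c(OC)ccc4c3=O)cc2)c(OC)cc1OC)c1ccc(OC)cc1
F3 | step 11 | rac-8-[4-(8-chloro-7-methoxy-4-oxo-4H-chromen-3-yl)phenoxy]-5,7-dimethoxy-3-(4-methoxyphenyl)chroman-4-one | O=C1c2c(OC)cc(OC)c(Oc3ccc(-c4coc5c(Cl)c(OC)ccc5c4=O)cc3)c2OCC1c1ccc(OC)cc1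
F4 | step 6 | 8-chloro-7-methoxy-3-[4-(4,4,5,5-tetramethyl-1,3,2-dioxaborolan-2-yl)phenyl]-4H-chromen-4-one | O=c1c(-c2ccc(B3OC(C)(C)C(C)(C)O3)cc2)coc2c(Cl)c(OC)ccc12
F5 | step 6 | [4-(8-chloro-7-methoxy-4-oxo-4H-chromen-3-yl)phenyl]boronic acid | O=c1c(-c2ccc(B(O)O)cc2)coc2c(Cl)c(OC)ccc12
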